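We read this flask at 30 min, so the useful question is turned round: what would have to be true of the given numbers for it not to be at rest by then?

X 0.19 M; Q 0.180 M; time 30 min

    X + Q → X.Q, rate k1*[X]^2*[Q]^0.5 (k1 = 4.5 /M^1.5/s)
    X.Q ⇌ J (K2 = 0.56, k2 = 0.16 /s)

- the reaction counts as stopped when no species that holds the X changes by six tenths of a point or more over the second half of the time
- run time (flask): 30 min

- which holds at 30 min: what has brought the reaction to rest, or that it has not come to rest (Q has run out first / forward and back rates have come level / it is still moving / all of X has reacted)
- conversion of X at 30 min
- amount of X.Q at 30 min, in percent of the X charged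
- amount of J at 30 min, in percent of the X charged

Using up the X in this flask takes as much Q as there is X, one for one, but the 0.180 M of Q stands 0.0100 M below the 0.19 M of X, so Q is the limiting reagent and [X] stays above [Q] by that gap. For the flask to be still moving, the last of Q would have to outlast the reading. Writing [X] as the gap plus [Q] and integrating the rate law, the half order lets [Q] reach zero in a finite time, less than 2 times what we call the gap time, one over k1 times the gap to the power three halves: 3.70 min. That bounds the run-out of Q in this flask at 7.41 min, shorter than the reading time by a factor of 4.05. X.Q and J relax with a half-life of 1.56 s, shorter still, so they share what Q has made in the ratio K2. We commit to a conversion of 94.7%, with 60.7% as X.Q and 34.0% as J.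

The forecast answers "Q has run out first", with conversion 94.7%, X.Q 60.7% and J 34%, on the ground that “the half order in Q lets it reach zero in a finite time”.

The simulated flask gives "Q has run out first", with conversion 94.7%, X.Q 60.7% and J 34.0%. In this flask Q stands at 0.973% of its charge at 3.00 min and at 0% at 15.0 min, readings on either side of our bound of 7.41 min. In the neighbour flask with 0.072 M of Q, the gap widens to 0.118 M and the gap time falls to 5.48 s, which bounds its run-out at 11.0 s. At 30.0 min that neighbour holds 0% of Q and 62.1% of its X, a conversion of 37.9%.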